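**Target:** (3S)-5,7-dihydroxy-3-(3-hydroxy-4-methoxy-5-prenylphenyl)-6-prenylchroman-4-one. Abbreviations: prenyl = 3-methylbut-2-en-1-yl, MOM = methoxymethyl, TIPS = triisopropylsilyl, pin = pinacolato.

## Structural features

The target is an isoflavanone. Ring A is a phloroglucinol-type benzene ring fused to ring C, a dihydropyranone made of O1, the C2 methylene, C3 and the C4 carbonyl; ring B is attached at C3. Ring A carries free hydroxyls at C5 and C7 and a prenyl group at C6. Ring B has the isovanillin pattern (3'-OH, 4'-OMe) with a second prenyl group at C5'. C3 is the only stereocentre; the [C@H] descriptor corresponds to (3S) with priorities C4 > C2 > C1' > H, and there is no neighbouring stereocentre. The C3–H bond is both benzylic and alpha to the ketone, so it epimerises through the enol under acid or base; C3 must therefore be set late and handled gently afterwards. The two trisubstituted alkenes are sensitive to acid (chroman formation with the ortho phenols at C5 and C7), to electrophilic halogen and to hydrogenation. The real difficulties are this labile stereocentre and the differentiation of the three ring A oxygens, so that the oxygen para to the prenyl group becomes O1 and the prenyl group ends at C6 and not C8. The key step uses the fact that C4 is a carbonyl carbon lying between the aryl carbon C4a and C3, which bears ring B and the exocyclic C2 methylene. C4 can therefore be brought in as carbon monoxide between a ring A iodide at C4a and a ring B 1-arylvinyl unit.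

## Logic of the disconnections

22 to 21: three O–CH2OMe bonds (at O5, O7 and O3') are cut. All phenols other than O1 are masked with one type of group, so only O1 can close ring C and a single final operation unmasks everything. The forward step must remove three acetals without enolising C3 and without acid-induced cyclisation of the C6 prenyl group.

21 to 19, through 20: the O1–C2 bond and the C3–H bond are cut. This takes the stereocentre back to a prochiral 1,1-disubstituted enone and removes ring C. The forward step must add O1 to the CH2 terminus and then transfer a proton to one face of C3, faster than any uncatalysed closure.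

19 to 18: the O1–Si bond is cut. O1 must stay masked while the enone is made under base, and the mask must differ from the acetals on O5 and O7. The forward step needs a fluoride source that is not basic enough to trigger ring closure.

18 to 9, 17 and 16: the C4a–C4 and C4–C3 bonds are cut. The molecule falls into two arenes of similar size and a one-carbon unit, and no stereochemistry is involved. The forward step needs CO insertion to precede transmetalation at a doubly ortho-substituted aryl–palladium centre, and the alkenylboronate must survive until then.

9 to 8 to 7: the O–Si bond and the C4a–I bond are cut. 7 has a mirror plane through O1 and the prenyl-bearing carbon, so its two ortho carbons are equivalent and iodination has no regiochemical issue. The forward step must iodinate the arene and not the prenyl alkene, and must stop at one iodine.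

7 to 3 and 4, through 5 and 6: the aryl–CH2 bond of the ring A prenyl group is cut at the carbon between the two acetal oxygens. Two cooperating directing groups define the metalation site, and the bulky silyl ether on the third oxygen shields its own neighbours. The forward step needs linear (SN2) allylation of the aryl metal.

3 to 2 to 1: one O–Si and two O–CH2 bonds are cut, back to the symmetric triol. Only the degree of alkylation has to be controlled, not the position.

16 to 15: the C–B bond and a C–H bond across the alkyne are cut. The forward step must place boron on the internal, aryl-bearing carbon.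

15 to 14: the alkyne is traced to the aldehyde by a one-carbon homologation. The base used must leave the aryl acetal and the prenyl group untouched.

14 to 12 and 13: the aryl–CH2 bond of the ring B prenyl group is cut at the brominated carbon. The forward coupling must tolerate the aldehyde and deliver the allyl unit without allylic transposition.

12 to 11 to 10: the O–CH2OMe bond and the O–CH3 bond are cut. Methylating the more acidic oxygen para to the formyl group fixes the 4'-OMe/3'-OH pattern. The forward step must be selective for that oxygen.

## Other disconnections considered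

Alternative 1: The cut is C2–C3. In the forward direction the alpha-diazo ketone A2 loses N2 at Rh2(PTTL)4, a divalent-rhodium dimer of the appropriate handedness for (3S), and the C3 carbene inserts into a C–H bond of the ortho methoxy group to give the tris-silyl ether A1.
- In favour: ring C and the C3 configuration arise in one catalytic event. The oxygen that becomes O1 needs no orthogonal protecting group because its methyl group becomes C2. No free phenol next to an enone ever exists. On these three points the alternative is better than the chosen plan.
- Against: a methyl C–H bond is the least reactive kind, and the closure is a six-ring insertion. The ether oxygen sits where oxonium-ylide formation followed by a Stevens-type shift can compete. Two electron-rich prenyl alkenes and two electron-rich arenes are available for intermolecular cyclopropanation and Buchner-type addition, and Wolff rearrangement is possible. A2 requires diazo transfer to a hindered deoxybenzoin. A1 still has to lose three silyl groups with fluoride while C3 is epimerisable.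
- Comparison: on structure both plans make the same C4–C3 deoxybenzoin connection. On mechanism the stereo-defining step is beyond close precedent in both, so they are equal there; the carbene route has more chemoselectivity hazards from the prenyl groups, whereas the bond-forming key step of the chosen plan has direct precedent. On step economy the alternative is equal or slightly better.

Alternative 2: The cut is the two aryl–CH2 bonds of the prenyl groups (C6 and C5'). In the forward direction the bis(1,1-dimethylallyl) ether A4 is heated, with Eu(fod)3 if needed, and two aromatic Claisen shifts with allylic inversion give the diprenyl compound A3.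
- In favour: the acid- and electrophile-sensitive alkenes appear last, so no earlier step has to tolerate them; this is better than the chosen plan, which carries both prenyl groups through iodination and palladium chemistry. Regiochemistry is dictated by the substrate, since O5 has only C6 free and O4' has only C5' free; here the two plans are equal.
- Against: the step builds neither the skeleton nor C3, so the (3S) core must come from a separate asymmetric synthesis. The stereocentre must survive the formation of two tertiary ethers, one of them at the chelated and hindered O5, and then heat or a Lewis acid. A3 still needs selective methylation at O4' next to a free O5–H without base-induced epimerisation, followed by desilylation.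
- Comparison: the pericyclic step itself is well precedented and in that respect safer than the stereo step of the chosen plan. On step economy it is clearly worse, and the C3 problem is only displaced.

Alternative 3: The cut is C4a–C5 of ring A. In the forward direction excess LiN(iPr)2 turns the pyranone keto ester A6 into a polyanion, C4a attacks the ester carbonyl, methoxide leaves and the new ring enolises to the isoflavone A5.
- In favour: the oxygenation pattern of ring A and the position of the C6 prenyl group are fixed by the chain. The three ring A oxygens never need differentiating and ring A needs no protecting groups; on this point the alternative is better than the chosen plan.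
- Against: A5 has an sp2 C3, so the stereocentre must still be made by an asymmetric conjugate reduction of C2=C3 in the presence of two prenyl alkenes and free phenols. The polyanion has several acidic sites, the pyranone can be opened by base, and A6 needs a long preparation.
- Comparison: on structure the convergence is similar. On mechanism the Claisen-type closure is a known kind of reaction and equal in reliability to the carbonylative coupling. On step economy and on stereocontrol the chosen plan is better, because its key product is one deprotection away from the stereo-defining step.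

Key step: step 11

Remark on the chemistry: a vanillin-type ring B building block (3-methoxy-4-hydroxy) would put the methyl ether on the wrong oxygen, because the target has the isovanillin pattern. Ring B is therefore started from commercial 3-bromo-4,5-dihydroxybenzaldehyde and methylated at the oxygen para to the formyl group.

Remark on the chemistry: the ring B phenol is carried as a MOM ether and not as a silyl ether. It then stays masked during ring closure and is removed in the last step with the other two acetals; the skeletons of both coupling partners are unchanged.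

Remark on the chemistry: the sense of induction in step 13 cannot be fixed on paper. Of the quinine- and quinidine-derived catalysts, the one that proves to give (3S) would be used.

## Route

Step 1
Reactants: 1 phloroglucinol
Product: 2 3,5-bis(methoxymethoxy)phenol
Conditions: MOMCl (2.0 equiv), i-Pr2NEt, DMF, 0 °C to rt; chromatography, mono- and tris-ethers recycled
Reagents that add atoms: chloromethyl methyl ether, COCCl
Why: O-alkylation of a symmetric triol; only the degree of alkylation needs control, and the bis-ether should be the main fraction near two equivalents of the hard electrophile.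

Step 2
Reactants: 2 3,5-bis(methoxymethoxy)phenol
Product: 3 [3,5-bis(methoxymethoxy)phenoxy]triisopropylsilane
Conditions: TIPSCl, imidazole, DMF, rt
Reagents that add atoms: chlorotriisopropylsilane, CC(C)[Si](Cl)(C(C)C)C(C)C
Why: Standard silylation of an unhindered phenol; the bulky, non-coordinating silyl ether tolerates n-BuLi and shields its own ortho positions in the next step.

Step 3
Reactants: 3 [3,5-bis(methoxymethoxy)phenoxy]triisopropylsilane; 4 prenyl bromide
Product: 7 3,5-bis(methoxymethoxy)-4-prenylphenol, via 4-lithio arene 5 (not isolated), via prenylated silyl ether 6 (not isolated)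
Conditions: n-BuLi, THF, 0 °C; CuI (10 mol %), 4, −78 °C to rt; then Bu4NF, THF, rt; aq. NH4Cl
Reagents that add atoms: none
Why: Directed ortho-metalation should occur at the carbon flanked by both MOM ethers, and copper-mediated SN2 allylation then gives the linear prenyl arene. Fluoride in the same flask removes the temporary silyl group and leaves the symmetric phenol with its hydroxyl para to the prenyl group.

Step 4
Reactants: 7 3,5-bis(methoxymethoxy)-4-prenylphenol
Product: 8 2-iodo-3,5-bis(methoxymethoxy)-4-prenylphenol
Conditions: I2 (1.0 equiv), NaHCO3, THF/H2O, 0 °C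
Reagents that add atoms: iodine, II
Why: Electrophilic iodination through the phenoxide, which is far more nucleophilic than an isolated trisubstituted alkene; the para position is blocked and the two ortho carbons are equivalent. One equivalent at low temperature and the deactivating first iodine should hold the reaction at the mono-iodide.

Step 5
Reactants: 8 2-iodo-3,5-bis(methoxymethoxy)-4-prenylphenol
Product: 9 [2-iodo-3,5-bis(methoxymethoxy)-4-prenylphenoxy]triisopropylsilane
Conditions: TIPSOTf, 2,6-lutidine, CH2Cl2, 0 °C to rt
Reagents that add atoms: triisopropylsilyl trifluoromethanesulfonate, CC(C)[Si](OS(=O)(=O)C(F)(F)F)(C(C)C)C(C)C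
Why: The silyl triflate is reactive enough for the hindered ortho-iodophenol, and the hindered base leaves the MOM acetals alone.

Step 6
Reactants: 10 3-bromo-4,5-dihydroxybenzaldehyde
Product: 11 3-bromo-5-hydroxy-4-methoxybenzaldehyde
Conditions: MeI (1.1 equiv), Li2CO3, DMF, 40 °C
Reagents that add atoms: iodomethane, CI
Why: Regioselective Williamson methylation; the hydroxyl para to the formyl group and ortho to bromine is the more acidic, so the weak base should ionise and alkylate it alone.

Step 7
Reactants: 11 3-bromo-5-hydroxy-4-methoxybenzaldehyde
Product: 12 3-bromo-4-methoxy-5-(methoxymethoxy)benzaldehyde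
Conditions: MOMCl, i-Pr2NEt, CH2Cl2, 0 °C to rt
Reagents that add atoms: chloromethyl methyl ether, COCCl
Why: Routine acetal protection of the remaining phenol; the MOM ether withstands the basic and organometallic steps that follow.

Step 8
Reactants: 12 3-bromo-4-methoxy-5-(methoxymethoxy)benzaldehyde; 13 tributyl(3-methylbut-2-en-1-yl)stannane
Product: 14 4-methoxy-3-(methoxymethoxy)-5-prenylbenzaldehyde
Conditions: Pd(PPh3)4 (5 mol %), DMF, 100 °C
Reagents that add atoms: none
Why: Stille coupling tolerates the free aldehyde, and the formyl group activates the bromide towards oxidative addition. Reductive elimination at the less hindered allyl terminus should give the linear prenyl arene.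

Step 9
Reactants: 14 4-methoxy-3-(methoxymethoxy)-5-prenylbenzaldehyde
Product: 15 5-ethynyl-2-methoxy-1-(methoxymethoxy)-3-prenylbenzene
Conditions: dimethyl (1-diazo-2-oxopropyl)phosphonate, K2CO3, MeOH, 0 °C to rt
Reagents that add atoms: dimethyl (1-diazo-2-oxopropyl)phosphonate, COP(=O)(OC)C(=[N+]=[N-])C(C)=O
Why: Ohira–Bestmann homologation of a non-enolisable aryl aldehyde; MOM ether and prenyl group are inert to carbonate in methanol.

Step 10
Reactants: 15 5-ethynyl-2-methoxy-1-(methoxymethoxy)-3-prenylbenzene
Product: 16 2-{1-[4-methoxy-3-(methoxymethoxy)-5-prenylphenyl]ethenyl}-4,4,5,5-tetramethyl-1,3,2-dioxaborolane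
Conditions: B2pin2, (SIMes)CuCl [chloro(1,3-dimesitylimidazolidin-2-ylidene)copper] (5 mol %), NaOt-Bu (5 mol %), MeOH (2 equiv), THF, −50 °C to rt
Reagents that add atoms: bis(pinacolato)diboron, CC1(C)OB(OC1(C)C)B1OC(C)(C)C(C)(C)O1
Why: Copper–boryl addition to the terminal alkyne followed by protonation of the C–Cu bond by methanol; with an N-aryl carbene ligand on monovalent copper, boron is delivered to the internal carbon of aryl alkynes. The trisubstituted prenyl alkene does not insert.

Step 11
Reactants: 9 [2-iodo-3,5-bis(methoxymethoxy)-4-prenylphenoxy]triisopropylsilane; 17 carbon monoxide; 16 2-{1-[4-methoxy-3-(methoxymethoxy)-5-prenylphenyl]ethenyl}-4,4,5,5-tetramethyl-1,3,2-dioxaborolane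
Product: 18 1-[2,4-bis(methoxymethoxy)-3-prenyl-6-(triisopropylsilyloxy)phenyl]-2-[4-methoxy-3-(methoxymethoxy)-5-prenylphenyl]prop-2-en-1-one
Conditions: Pd(PPh3)4 (5 mol %), K2CO3 (3 equiv), H2O (few equiv), CO (1 atm), anisole, 80 °C
Reagents that add atoms: none
Why: Zerovalent palladium should add oxidatively to the C4a–I bond of 9, the electron-rich aryl group then migrates to coordinated CO to give an aroyl complex of divalent palladium, carbonate-activated 16 transfers its 1-arylvinyl group, and reductive elimination joins C4 to C3 and returns the catalyst. The closest known reaction type is the carbonylative Suzuki–Miyaura coupling of aryl iodides, including doubly ortho-substituted ones, with alkenylboron reagents to give aryl vinyl ketones. No ring is closed and no stereocentre is formed, so neither a mode of closure nor a stereocontrol element arises; the step forms C4a–C4 and C4–C3 in one operation. The selectivity needed is CO insertion ahead of transmetalation, so that the ketone and not the directly coupled 1,1-diarylethene is formed. The substrate secures this because the silyloxy and MOM-oxy groups flanking the C–Pd bond hinder approach of the boronate to the aryl complex, whereas the acyl complex, one atom further out, is accessible. The silyl ether on O1 keeps the phenol masked, so the enone cannot cyclise without stereocontrol under carbonate, and the nearly anhydrous medium limits conjugate addition to the product. The trisubstituted prenyl alkenes are too hindered to insert into the acyl–palladium bond, and neither is placed for an intramolecular Heck reaction.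

Step 12
Reactants: 18 1-[2,4-bis(methoxymethoxy)-3-prenyl-6-(triisopropylsilyloxy)phenyl]-2-[4-methoxy-3-(methoxymethoxy)-5-prenylphenyl]prop-2-en-1-one
Product: 19 1-[6-hydroxy-2,4-bis(methoxymethoxy)-3-prenylphenyl]-2-[4-methoxy-3-(methoxymethoxy)-5-prenylphenyl]prop-2-en-1-one
Conditions: HF·pyridine, pyridine, THF, 0 °C; cold pH 7 work-up, used at once
Reagents that add atoms: none
Why: Fluoride-mediated cleavage of the aryl silyl ether under buffered, weakly acidic conditions that leave MOM acetals and alkenes intact. The absence of a free base and the hydrogen bond from the new phenol to the ketone should hold back premature ring closure.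

Step 13
Reactants: 19 1-[6-hydroxy-2,4-bis(methoxymethoxy)-3-prenylphenyl]-2-[4-methoxy-3-(methoxymethoxy)-5-prenylphenyl]prop-2-en-1-one
Product: 21 (3S)-5,7-bis(methoxymethoxy)-3-[4-methoxy-3-(methoxymethoxy)-5-prenylphenyl]-6-prenylchroman-4-one, via 2H-chromen-4-ol enol 20 (not isolated)
Conditions: quinine- or quinidine-derived 9-amino(9-deoxy)epi squaramide bearing a 3,5-bis(trifluoromethyl)phenyl group (10 mol %, the pseudoenantiomer that leads to the 3S product), toluene, −20 °C
Reagents that add atoms: none
Why: Proposed new method: the squaramide N–H bonds should bind the enone carbonyl while the quinuclidine nitrogen deprotonates the phenol; 6-endo-trig oxa-Michael addition of O1 to the CH2 terminus gives the catalyst-bound enol 20, and the quinuclidinium N–H then delivers the proton to one face of C3 inside the ion pair, which sets the (3S) centre under kinetic control. The closest known reaction types are bifunctional cinchona-catalysed conjugate addition with enantioselective protonation of alpha-substituted acceptors (thiol nucleophiles) and cinchona-catalysed intramolecular oxa-Michael closures to chromanones that set C2. Low temperature, a non-polar solvent and prompt removal of the catalyst are meant to prevent later epimerisation of the acidic C3–H.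

Step 14
Reactants: 21 (3S)-5,7-bis(methoxymethoxy)-3-[4-methoxy-3-(methoxymethoxy)-5-prenylphenyl]-6-prenylchroman-4-one
Product: 22 (3S)-5,7-dihydroxy-3-(3-hydroxy-4-methoxy-5-prenylphenyl)-6-prenylchroman-4-one
Conditions: ZnBr2, n-PrSH, CH2Cl2, 0 °C, short reaction time; pH 7 buffer quench
Reagents that add atoms: none
Why: Lewis-acid-assisted transfer of the methoxymethyl groups to the thiol cleaves aryl MOM ethers within minutes without a protic acid. This should spare the prenyl groups from chroman formation and leave too little time for enolisation at C3.

## Compound list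

1 | phloroglucinol (benzene-1,3,5-triol) | Oc1cc(O)cc(O)c1 | starting material
2 | 3,5-bis(methoxymethoxy)phenol | COCOc1cc(O)cc(OCOC)c1 | intermediate
3 | [3,5-bis(methoxymethoxy)phenoxy]triisopropylsilane | COCOc1cc(O[Si](C(C)C)(C(C)C)C(C)C)cc(OCOC)c1 | intermediate
4 | prenyl bromide (1-bromo-3-methylbut-2-ene) | CC(C)=CCBr | starting material
5 | {2,6-bis(methoxymethoxy)-4-[(triisopropylsilyl)oxy]phenyl}lithium | [Li]c1c(OCOC)cc(O[Si](C(C)C)(C(C)C)C(C)C)cc1OCOC | intermediate
6 | [3,5-bis(methoxymethoxy)-4-(3-methylbut-2-en-1-yl)phenoxy]triisopropylsilane | COCOc1cc(O[Si](C(C)C)(C(C)C)C(C)C)cc(OCOC)c1CC=C(C)C | intermediate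
7 | 3,5-bis(methoxymethoxy)-4-(3-methylbut-2-en-1-yl)phenol | COCOc1cc(O)cc(OCOC)c1CC=C(C)C | intermediate
8 | 2-iodo-3,5-bis(methoxymethoxy)-4-(3-methylbut-2-en-1-yl)phenol | COCOc1cc(O)c(I)c(OCOC)c1CC=C(C)C | intermediate
9 | [2-iodo-3,5-bis(methoxymethoxy)-4-(3-methylbut-2-en-1-yl)phenoxy]triisopropylsilane | CC(C)[Si](C(C)C)(C(C)C)Oc1cc(OCOC)c(CC=C(C)C)c(OCOC)c1I | intermediate
10 | 3-bromo-4,5-dihydroxybenzaldehyde | O=Cc1cc(O)c(O)c(Br)c1 | starting material
11 | 3-bromo-5-hydroxy-4-methoxybenzaldehyde | COc1c(O)cc(C=O)cc1Br | intermediate
12 | 3-bromo-4-methoxy-5-(methoxymethoxy)benzaldehyde | COCOc1cc(C=O)cc(Br)c1OC | intermediate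
13 | tributyl(3-methylbut-2-en-1-yl)stannane | CCCC[Sn](CCCC)(CCCC)CC=C(C)C | starting material
14 | 4-methoxy-3-(methoxymethoxy)-5-(3-methylbut-2-en-1-yl)benzaldehyde | COCOc1cc(C=O)cc(CC=C(C)C)c1OC | intermediate
15 | 5-ethynyl-2-methoxy-1-(methoxymethoxy)-3-(3-methylbut-2-en-1-yl)benzene | COCOc1cc(C#C)cc(CC=C(C)C)c1OC | intermediate
16 | 2-{1-[4-methoxy-3-(methoxymethoxy)-5-(3-methylbut-2-en-1-yl)phenyl]ethenyl}-4,4,5,5-tetramethyl-1,3,2-dioxaborolane | C=C(B1OC(C)(C)C(C)(C)O1)c1cc(OCOC)c(OC)c(CC=C(C)C)c1 | intermediate
17 | carbon monoxide | [C-]#[O+] | starting material
18 | 1-[2,4-bis(methoxymethoxy)-3-(3-methylbut-2-en-1-yl)-6-(triisopropylsilyloxy)phenyl]-2-[4-methoxy-3-(methoxymethoxy)-5-(3-methylbut-2-en-1-yl)phenyl]prop-2-en-1-one | C=C(C(=O)c1c(O[Si](C(C)C)(C(C)C)C(C)C)cc(OCOC)c(CC=C(C)C)c1OCOC)c1cc(OCOC)c(OC)c(CC=C(C)C)c1 | intermediate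
19 | 1-[6-hydroxy-2,4-bis(methoxymethoxy)-3-(3-methylbut-2-en-1-yl)phenyl]-2-[4-methoxy-3-(methoxymethoxy)-5-(3-methylbut-2-en-1-yl)phenyl]prop-2-en-1-one | C=C(C(=O)c1c(O)cc(OCOC)c(CC=C(C)C)c1OCOC)c1cc(OCOC)c(OC)c(CC=C(C)C)c1 | intermediate
20 | 3-[4-methoxy-3-(methoxymethoxy)-5-(3-methylbut-2-en-1-yl)phenyl]-5,7-bis(methoxymethoxy)-6-(3-methylbut-2-en-1-yl)-2H-chromen-4-ol | COc1c(OCOC)cc(C2=C(O)c3c(OCOC)c(CC=C(C)C)c(OCOC)cc3OC2)cc1CC=C(C)C | intermediate
21 | (3S)-5,7-bis(methoxymethoxy)-3-[4-methoxy-3-(methoxymethoxy)-5-(3-methylbut-2-en-1-yl)phenyl]-6-(3-methylbut-2-en-1-yl)chroman-4-one | COc1c(OCOC)cc([C@H]2COc3cc(OCOC)c(CC=C(C)C)c(OCOC)c3C2=O)cc1CC=C(C)C | intermediate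
22 | (3S)-5,7-dihydroxy-3-[3-hydroxy-4-methoxy-5-(3-methylbut-2-en-1-yl)phenyl]-6-(3-methylbut-2-en-1-yl)chroman-4-one | COc1c(O)cc([C@H]2COc3cc(O)c(CC=C(C)C)c(O)c3C2=O)cc1CC=C(C)C | target

## Step count and risk

Total step count: 14. Longest linear sequence: 9 steps (steps 1–5, then 11–14; the ring B branch, steps 6–10 then 11–14, is equally long).

Least certain steps:

Step 13 (bears the label). The most likely failure is an uncatalysed or non-selective ring closure that outruns the catalyst-bound pathway, already during the desilylation of step 12 or on work-up. Weak facial discrimination in the proton transfer, or slow epimerisation of the acidic C3–H by the basic catalyst after closure, are the other risks, since the proton transfer is not held as tightly as a bond-forming event. The fallback uses known chemistry and sets out from 19. Triethylamine in CH2Cl2 closes ring C without stereocontrol to give the racemic chromanone F1. Noyori-type asymmetric transfer hydrogenation with RuCl[(S,S)-TsDPEN](p-cymene) and HCO2H/Et3N, under dynamic kinetic resolution through the rapidly enolising C3, should then give the cis-(3S,4S)-chroman-4-ol F2; the catalyst antipode would be used if the sense proved opposite. Oxidation of the benzylic alcohol with Dess–Martin periodinane buffered with NaHCO3 returns to the route at 21.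

Step 11 (key step). The most likely failures are slow oxidative addition and slow transmetalation at the doubly ortho-substituted centre. These leave time for protodeboronation of the alkenylboronate, for direct coupling without CO, or for reduction of the iodide; base-induced conjugate addition to the product enone is a further risk. The fallback builds the same enone without CO, sets out from 9 and 15 and returns at 18. Anti-Markovnikov hydration of 15 (Cy2BH, then NaBO3·4H2O) gives the arylacetaldehyde F3. Iodine–magnesium exchange on 9 with i-PrMgCl·LiCl gives the aryl Grignard reagent F4, which adds to F3 to give the secondary alcohol F5. Dess–Martin oxidation gives the deoxybenzoin F6, and alpha-methylenation with paraformaldehyde and diisopropylammonium trifluoroacetate gives 18.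

Step 10. The internal selectivity of the copper–boryl addition may erode, because the electron-rich aryl group weakens the electronic bias that directs boron to the aryl-bearing carbon, and the two vinylboronates would then have to be separated. The fallback sets out from 14 and returns at 16. MeMgBr addition gives the 1-arylethanol F7, Dess–Martin oxidation gives the acetophenone F8, and KN(SiMe3)2 with PhNTf2 gives the enol triflate F9. Miyaura borylation of F9 (B2pin2, PdCl2(PPh3)2, PPh3, KOPh, toluene, 50 °C) gives 16.

Step 4. Competing attack of the iodinating agent on the prenyl double bond, or a second iodination at the other ortho carbon, would lower the yield of the mono-iodide. The fallback avoids electrophilic iodine on a free phenol. It sets out from 6, isolated by omitting the fluoride treatment in step 3. MOM-directed ortho-lithiation (n-BuLi, TMEDA, THF, −78 °C) gives the aryllithium F10, and an iodine quench at −78 °C gives 9 directly, so the route is rejoined at 9 without passing through 7 and 8. The low temperature is meant to suppress silyl migration from oxygen to the lithiated carbon.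

## Further compounds

F1 | step 13 | racemic 5,7-bis(methoxymethoxy)-3-[4-methoxy-3-(methoxymethoxy)-5-(3-methylbut-2-en-1-yl)phenyl]-6-(3-methylbut-2-en-1-yl)chroman-4-one | COc1c(OCOC)cc(C2COc3cc(OCOC)c(CC=C(C)C)c(OCOC)c3C2=O)cc1CC=C(C)C
F2 | step 13 | (3S,4S)-5,7-bis(methoxymethoxy)-3-[4-methoxy-3-(methoxymethoxy)-5-(3-methylbut-2-en-1-yl)phenyl]-6-(3-methylbut-2-en-1-yl)chroman-4-ol | COc1c(OCOC)cc([C@H]2COc3cc(OCOC)c(CC=C(C)C)c(OCOC)c3[C@H]2O)cc1CC=C(C)C
F3 | step 11 | 2-[4-methoxy-3-(methoxymethoxy)-5-(3-methylbut-2-en-1-yl)phenyl]acetaldehyde | COCOc1cc(CC=O)cc(CC=C(C)C)c1OC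
F4 | step 11 | [2,4-bis(methoxymethoxy)-3-(3-methylbut-2-en-1-yl)-6-(triisopropylsilyloxy)phenyl]magnesium chloride | CC(C)[Si](C(C)C)(C(C)C)Oc1cc(OCOC)c(CC=C(C)C)c(OCOC)c1[Mg]Cl
F5 | step 11 | 1-[2,4-bis(methoxymethoxy)-3-(3-methylbut-2-en-1-yl)-6-(triisopropylsilyloxy)phenyl]-2-[4-methoxy-3-(methoxymethoxy)-5-(3-methylbut-2-en-1-yl)phenyl]ethan-1-ol (racemic) | OC(Cc1cc(OCOC)c(OC)c(CC=C(C)C)c1)c1c(O[Si](C(C)C)(C(C)C)C(C)C)cc(OCOC)c(CC=C(C)C)c1OCOC
F6 | step 11 | 1-[2,4-bis(methoxymethoxy)-3-(3-methylbut-2-en-1-yl)-6-(triisopropylsilyloxy)phenyl]-2-[4-methoxy-3-(methoxymethoxy)-5-(3-methylbut-2-en-1-yl)phenyl]ethan-1-one | O=C(Cc1cc(OCOC)c(OC)c(CC=C(C)C)c1)c1c(O[Si](C(C)C)(C(C)C)C(C)C)cc(OCOC)c(CC=C(C)C)c1OCOC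
F7 | step 10 | 1-[4-methoxy-3-(methoxymethoxy)-5-(3-methylbut-2-en-1-yl)phenyl]ethan-1-ol (racemic) | COCOc1cc(C(C)O)cc(CC=C(C)C)c1OC
F8 | step 10 | 1-[4-methoxy-3-(methoxymethoxy)-5-(3-methylbut-2-en-1-yl)phenyl]ethan-1-one | COCOc1cc(C(C)=O)cc(CC=C(C)C)c1OC
F9 | step 10 | 1-[4-methoxy-3-(methoxymethoxy)-5-(3-methylbut-2-en-1-yl)phenyl]ethenyl trifluoromethanesulfonate | COCOc1cc(C(=C)OS(=O)(=O)C(F)(F)F)cc(CC=C(C)C)c1OC
F10 | step 4 | [2,4-bis(methoxymethoxy)-3-(3-methylbut-2-en-1-yl)-6-(triisopropylsilyloxy)phenyl]lithium | [Li]c1c(O[Si](C(C)C)(C(C)C)C(C)C)cc(OCOC)c(CC=C(C)C)c1OCOC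
A1 | alternative 1 | (3S)-5,7-bis(tert-butyldimethylsilyloxy)-3-[3-(tert-butyldimethylsilyloxy)-4-methoxy-5-(3-methylbut-2-en-1-yl)phenyl]-6-(3-methylbut-2-en-1-yl)chroman-4-one | COc1c(O[Si](C)(C)C(C)(C)C)cc([C@H]2COc3cc(O[Si](C)(C)C(C)(C)C)c(CC=C(C)C)c(O[Si](C)(C)C(C)(C)C)c3C2=O)cc1CC=C(C)C
A2 | alternative 1 | 1-[2,4-bis(tert-butyldimethylsilyloxy)-6-methoxy-3-(3-methylbut-2-en-1-yl)phenyl]-2-[3-(tert-butyldimethylsilyloxy)-4-methoxy-5-(3-methylbut-2-en-1-yl)phenyl]-2-diazoethan-1-one | COc1cc(O[Si](C)(C)C(C)(C)C)c(CC=C(C)C)c(O[Si](C)(C)C(C)(C)C)c1C(=O)C(=[N+]=[N-])c1cc(O[Si](C)(C)C(C)(C)C)c(OC)c(CC=C(C)C)c1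
A3 | alternative 2 | (3S)-7-(tert-butyldimethylsilyloxy)-3-[3-(tert-butyldimethylsilyloxy)-4-hydroxy-5-(3-methylbut-2-en-1-yl)phenyl]-5-hydroxy-6-(3-methylbut-2-en-1-yl)chroman-4-one | Oc1c(O[Si](C)(C)C(C)(C)C)cc([C@H]2COc3cc(O[Si](C)(C)C(C)(C)C)c(CC=C(C)C)c(O)c3C2=O)cc1CC=C(C)C
A4 | alternative 2 | (3S)-7-(tert-butyldimethylsilyloxy)-3-[3-(tert-butyldimethylsilyloxy)-4-(2-methylbut-3-en-2-yloxy)phenyl]-5-(2-methylbut-3-en-2-yloxy)chroman-4-one | C=CC(C)(C)Oc1ccc([C@H]2COc3cc(O[Si](C)(C)C(C)(C)C)cc(OC(C)(C)C=C)c3C2=O)cc1O[Si](C)(C)C(C)(C)C
A5 | alternative 3 | 5,7-dihydroxy-3-[4-methoxy-3-(3-methylbut-2-en-1-yl)-5-(triisopropylsilyloxy)phenyl]-6-(3-methylbut-2-en-1-yl)-4H-chromen-4-one | COc1c(O[Si](C(C)C)(C(C)C)C(C)C)cc(-c2coc3cc(O)c(CC=C(C)C)c(O)c3c2=O)cc1CC=C(C)C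
A6 | alternative 3 | methyl 2-(3-methylbut-2-en-1-yl)-3-oxo-4-{5-[4-methoxy-3-(3-methylbut-2-en-1-yl)-5-(triisopropylsilyloxy)phenyl]-4-oxo-4H-pyran-2-yl}butanoate | COC(=O)C(CC=C(C)C)C(=O)Cc1cc(=O)c(-c2cc(O[Si](C(C)C)(C(C)C)C(C)C)c(OC)c(CC=C(C)C)c2)co1
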